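**Strategy**

Everything rests on cutting the C4–C4a bond of ring C. Ring A is carried as a 4-benzyloxy-3,5-dimethoxyphenyl ether whose two carbons ortho to O1 are equivalent by mirror symmetry and are each flanked ortho and para by the future C5 and C7 methoxyls. The tethered C4 acyl group attacks one of them and closes the pyranone in a single Friedel–Crafts operation without any regiochemical choice. The precursor is a (2R,3R)-3-aryloxy-3-aryl-2-methoxypropanoic acid that already holds C2 and C3, assembled by an auxiliary-controlled syn glycolate aldol and a Mitsunobu inversion. Chelation-directed removal of the C5 methyl together with both benzyl groups finishes the target.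

Key step: step 7

Assumption: the target SMILES is read as the (2R,3R), 2,3-trans dihydroflavonol; 3-(benzyloxy)-4-methoxybenzaldehyde, methoxyacetyl chloride and (R)-4-benzyl-1,3-oxazolidin-2-one are taken as catalogue compounds.

**Route**

Step 1
Reactants: 1 (R)-4-benzyl-1,3-oxazolidin-2-one; 2 methoxyacetyl chloride
Product: 4 (R)-4-benzyl-3-(methoxyacetyl)-1,3-oxazolidin-2-one, via lithium oxazolidinide 3 (not isolated)
Conditions: nBuLi, THF, −78 °C; then 2, −78 → 0 °C
Reagents that add atoms: none
Why: N-acylation of a lithiated oxazolidinone with an acid chloride is the standard entry to N-acyl imides of this type, and the auxiliary stereocentre is not touched.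

Step 2
Reactants: 4 (R)-4-benzyl-3-(methoxyacetyl)-1,3-oxazolidin-2-one; 5 3-(benzyloxy)-4-methoxybenzaldehyde
Product: 7 (4R)-4-benzyl-3-[(2R,3S)-3-[3-(benzyloxy)-4-methoxyphenyl]-3-hydroxy-2-methoxypropanoyl]-1,3-oxazolidin-2-one, via dibutylboron Z-enolate 6 (not isolated)
Conditions: Bu2BOTf, Et3N, CH2Cl2, −78 → 0 °C; then 5, −78 → 0 °C; pH 7 buffer, MeOH, 30% H2O2, 0 °C
Reagents that add atoms: none
Why: In this auxiliary-controlled syn glycolate aldol the Z-boron enolate should react through a dipole-minimised Zimmerman–Traxler chair in which the (R)-benzyl group shields one enolate face, so that C2 (R) and C3 (S) of the propanoyl chain are set together as the 2,3-syn pair.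

Step 3
Reactants: 8 syringaldehyde (4-hydroxy-3,5-dimethoxybenzaldehyde)
Product: 9 4-(benzyloxy)-3,5-dimethoxybenzaldehyde
Conditions: BnBr, K2CO3, DMF, rt
Reagents that add atoms: benzyl bromide, BrCc1ccccc1
Why: Williamson etherification of an acidic, unhindered para-formyl phenoxide with a benzylic bromide is dependable and leaves the aldehyde untouched.

Step 4
Reactants: 9 4-(benzyloxy)-3,5-dimethoxybenzaldehyde
Product: 11 4-(benzyloxy)-3,5-dimethoxyphenol, via aryl formate 10 (not isolated)
Conditions: mCPBA, CH2Cl2, 0 °C → rt; aq NaHCO3 wash; then K2CO3 (cat.), MeOH, rt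
Reagents that add atoms: 3-chloroperoxybenzoic acid (mCPBA), OOC(=O)c1cccc(Cl)c1
Why: In this Baeyer–Villiger (Dakin-type) oxidation the electron-rich trialkoxyaryl group should migrate in preference to hydrogen to give the aryl formate, whose methanolysis frees the mirror-symmetric phenol.

Step 5
Reactants: 7 (4R)-4-benzyl-3-[(2R,3S)-3-[3-(benzyloxy)-4-methoxyphenyl]-3-hydroxy-2-methoxypropanoyl]-1,3-oxazolidin-2-one; 11 4-(benzyloxy)-3,5-dimethoxyphenol
Product: 12 (4R)-4-benzyl-3-[(2R,3R)-3-[4-(benzyloxy)-3,5-dimethoxyphenoxy]-3-[3-(benzyloxy)-4-methoxyphenyl]-2-methoxypropanoyl]-1,3-oxazolidin-2-one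
Conditions: PPh3, DIAD, toluene, 0 °C → rt
Reagents that add atoms: none
Why: In this Mitsunobu etherification the phenol (pKa about 10) should displace the alkoxyphosphonium group by SN2 and invert C3 from S to R, while the electron-withdrawing α-methoxy imide and the non-polar solvent work against ionisation at the benzylic carbon and the conformationally locked imide α-hydrogen is slow to be removed.

Step 6
Reactants: 12 (4R)-4-benzyl-3-[(2R,3R)-3-[4-(benzyloxy)-3,5-dimethoxyphenoxy]-3-[3-(benzyloxy)-4-methoxyphenyl]-2-methoxypropanoyl]-1,3-oxazolidin-2-one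
Product: 14 (2R,3R)-3-[4-(benzyloxy)-3,5-dimethoxyphenoxy]-3-[3-(benzyloxy)-4-methoxyphenyl]-2-methoxypropanoic acid, via peroxy acid 13 (not isolated)
Conditions: LiOH, 30% H2O2, THF/H2O (3:1), 0 °C; then aq Na2SO3; 1 M HCl to pH 3
Reagents that add atoms: hydrogen peroxide, OO
Why: In this hydroperoxide cleavage of an N-acyl oxazolidinone the weakly basic, strongly nucleophilic hydroperoxide should attack the exocyclic carbonyl at 0 °C without epimerising C2 or expelling the β-aryloxide, and sulfite reduces the peroxy acid to the acid.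

Step 7
Reactants: 14 (2R,3R)-3-[4-(benzyloxy)-3,5-dimethoxyphenoxy]-3-[3-(benzyloxy)-4-methoxyphenyl]-2-methoxypropanoic acid
Product: 16 (2R,3R)-6-(benzyloxy)-2-[3-(benzyloxy)-4-methoxyphenyl]-3,5,7-trimethoxychroman-4-one, via acid chloride 15 (not isolated)
Conditions: 1-chloro-N,N,2-trimethylprop-1-en-1-amine, CH2Cl2, 0 °C → rt; then SnCl4 (2.2 equiv), −78 → −40 °C; aq NaHCO3
Reagents that add atoms: none
Why: The chloroenamine should convert the acid into acid chloride 15 without releasing acid, and SnCl4, held by the acyl chloride and the α-methoxy oxygen, should make the acyl carbon electrophilic enough to be attacked by the ring A carbon ortho to the ether oxygen, after which loss of a proton restores the arene (intramolecular Friedel–Crafts acylation). The closest known reaction type is the cyclisation of 3-aryloxypropanoic acids or their chlorides to chroman-4-ones. Ring C closes in a 6-membered mode (6-exo-trig at the acyl carbon) through the tether C8a–O1–C2–C3–C4, forming the C4–C4a bond. No stereocentre is created: C2 and C3 come from 14, and C3, now α to the ketone, can only drift towards the more stable 2,3-trans diequatorial arrangement that is wanted. Regioselectivity is not at issue because the two ortho carbons of the symmetric ring A are equivalent. Chemoselectivity over acylation of ring B (5-membered indanone closure), over ionisation of the C2–O1 benzylic ether and over loss of CO from the α-alkoxy acyl species should follow from the very high nucleophilicity of a carbon flanked ortho, ortho and para by three oxygens, which allows reaction at −78 °C.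

Step 8
Reactants: 16 (2R,3R)-6-(benzyloxy)-2-[3-(benzyloxy)-4-methoxyphenyl]-3,5,7-trimethoxychroman-4-one
Product: 17 (2R,3R)-5,6-dihydroxy-2-(3-hydroxy-4-methoxyphenyl)-3,7-dimethoxychroman-4-one (CNP0393633.1)
Conditions: BCl3 (1 M in CH2Cl2, 6 equiv), C6HMe5 (6 equiv), CH2Cl2, −78 → 0 °C; then MeOH, H2O
Reagents that add atoms: none
Why: In this Lewis-acid dealkylation, boron held in a 6-membered chelate between the C4 carbonyl and the C5 oxygen should cleave that methyl ether alone among the four, while both benzyl ethers are cleaved at low temperature with pentamethylbenzene trapping the benzyl cation, so the C3, C7 and C4' methyl ethers and both stereocentres should survive.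

**Compound list**

1 | (R)-4-benzyl-1,3-oxazolidin-2-one | O=C1N[C@H](Cc2ccccc2)CO1 | starting material
2 | methoxyacetyl chloride | COCC(=O)Cl | starting material
3 | lithium salt of (R)-4-benzyl-1,3-oxazolidin-2-one (lithium oxazolidinide) | [Li+].O=C1[N-][C@H](Cc2ccccc2)CO1 | intermediate
4 | (R)-4-benzyl-3-(methoxyacetyl)-1,3-oxazolidin-2-one | COCC(=O)N1[C@H](Cc2ccccc2)COC1=O | intermediate
5 | 3-(benzyloxy)-4-methoxybenzaldehyde | COc1ccc(C=O)cc1OCc1ccccc1 | starting material
6 | (R,Z)-4-benzyl-3-{1-[(dibutylboranyl)oxy]-2-methoxyethenyl}-1,3-oxazolidin-2-one (dibutylboron Z-enolate) | CO/C=C(\OB(CCCC)CCCC)N1[C@H](Cc2ccccc2)COC1=O | intermediate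
7 | (4R)-4-benzyl-3-[(2R,3S)-3-[3-(benzyloxy)-4-methoxyphenyl]-3-hydroxy-2-methoxypropanoyl]-1,3-oxazolidin-2-one | COc1ccc([C@@H]([C@@H](OC)C(=O)N2[C@H](Cc3ccccc3)COC2=O)O)cc1OCc1ccccc1 | intermediate
8 | syringaldehyde (4-hydroxy-3,5-dimethoxybenzaldehyde) | COc1cc(C=O)cc(OC)c1O | starting material
9 | 4-(benzyloxy)-3,5-dimethoxybenzaldehyde | COc1cc(C=O)cc(OC)c1OCc1ccccc1 | intermediate
10 | 4-(benzyloxy)-3,5-dimethoxyphenyl formate | COc1cc(OC=O)cc(OC)c1OCc1ccccc1 | intermediate
11 | 4-(benzyloxy)-3,5-dimethoxyphenol | COc1cc(O)cc(OC)c1OCc1ccccc1 | intermediate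
12 | (4R)-4-benzyl-3-[(2R,3R)-3-[4-(benzyloxy)-3,5-dimethoxyphenoxy]-3-[3-(benzyloxy)-4-methoxyphenyl]-2-methoxypropanoyl]-1,3-oxazolidin-2-one | COc1ccc([C@H]([C@@H](OC)C(=O)N2[C@H](Cc3ccccc3)COC2=O)Oc2cc(OC)c(OCc3ccccc3)c(OC)c2)cc1OCc1ccccc1 | intermediate
13 | (2R,3R)-3-[4-(benzyloxy)-3,5-dimethoxyphenoxy]-3-[3-(benzyloxy)-4-methoxyphenyl]-2-methoxypropaneperoxoic acid | COc1ccc([C@H]([C@@H](OC)C(=O)OO)Oc2cc(OC)c(OCc3ccccc3)c(OC)c2)cc1OCc1ccccc1 | intermediate
14 | (2R,3R)-3-[4-(benzyloxy)-3,5-dimethoxyphenoxy]-3-[3-(benzyloxy)-4-methoxyphenyl]-2-methoxypropanoic acid | COc1ccc([C@H]([C@@H](OC)C(=O)O)Oc2cc(OC)c(OCc3ccccc3)c(OC)c2)cc1OCc1ccccc1 | intermediate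
15 | (2R,3R)-3-[4-(benzyloxy)-3,5-dimethoxyphenoxy]-3-[3-(benzyloxy)-4-methoxyphenyl]-2-methoxypropanoyl chloride | COc1ccc([C@H]([C@@H](OC)C(=O)Cl)Oc2cc(OC)c(OCc3ccccc3)c(OC)c2)cc1OCc1ccccc1 | intermediate
16 | (2R,3R)-6-(benzyloxy)-2-[3-(benzyloxy)-4-methoxyphenyl]-3,5,7-trimethoxychroman-4-one | COc1ccc([C@H]2Oc3cc(OC)c(OCc4ccccc4)c(OC)c3C(=O)[C@@H]2OC)cc1OCc1ccccc1 | intermediate
17 | (2R,3R)-5,6-dihydroxy-2-(3-hydroxy-4-methoxyphenyl)-3,7-dimethoxychroman-4-one | COc1ccc([C@H]2Oc3cc(OC)c(O)c(O)c3C(=O)[C@@H]2OC)cc1O | target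

**Step count**

Total steps: 8. Longest linear sequence: 6 (steps 1, 2, 5, 6, 7, 8; the branch through steps 3 and 4 is of equal length).

**Steps most likely to fail**

Step 7. The Lewis acid may ionise the C2–O1 benzylic ether (a para-methoxybenzylic position), the α-methoxy acyl species may lose CO, or the aryloxide may be expelled by β-elimination on activation. The fallback avoids acid and acyl cations altogether. Setting out from acid 14, coupling with N,O-dimethylhydroxylamine hydrochloride (EDC·HCl, HOBt, N-methylmorpholine, CH2Cl2, 0 °C) should give the N-methoxy-N-methylamide (2R,3R)-3-[4-(benzyloxy)-3,5-dimethoxyphenoxy]-3-[3-(benzyloxy)-4-methoxyphenyl]-N,2-dimethoxy-N-methylpropanamide F1. NBS (1.0 equiv, MeCN, −20 °C) should brominate ring A, by far the most electron-rich arene, at one of its two equivalent carbons ortho to the ether oxygen, giving the aryl bromide (2R,3R)-3-[4-(benzyloxy)-2-bromo-3,5-dimethoxyphenoxy]-3-[3-(benzyloxy)-4-methoxyphenyl]-N,2-dimethoxy-N-methylpropanamide F2. Bromine–lithium exchange (nBuLi, THF, −78 °C) and attack of the aryllithium on the amide (Parham cyclisation) would form the same C4–C4a bond and return to the route at chromanone 16.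

Step 5. Dehydration across C2–C3 of the β-hydroxy imide may compete with substitution, and partial ionisation of the activated benzylic alcohol may erode the configuration at C3. The fallback moves the etherification to the alcohol oxidation level, where no acidic α-hydrogen is present. From aldol adduct 7, LiBH4 (THF, 1 equiv MeOH, 0 °C) should remove the auxiliary reductively to give the diol (1S,2S)-1-[3-(benzyloxy)-4-methoxyphenyl]-2-methoxypropane-1,3-diol F3. TBSCl and imidazole (CH2Cl2, 0 °C) should silylate only the primary hydroxyl, giving the silyl ether (1S,2S)-1-[3-(benzyloxy)-4-methoxyphenyl]-3-[(tert-butyldimethylsilyl)oxy]-2-methoxypropan-1-ol F4. Mitsunobu etherification with phenol 11 (PPh3, DIAD, toluene, 0 °C → rt) should give, with inversion, the aryl ether tert-butyl{[(2S,3R)-3-[4-(benzyloxy)-3,5-dimethoxyphenoxy]-3-[3-(benzyloxy)-4-methoxyphenyl]-2-methoxypropyl]oxy}dimethylsilane F5. TBAF (THF, 0 °C) should free the primary alcohol (2S,3R)-3-[4-(benzyloxy)-3,5-dimethoxyphenoxy]-3-[3-(benzyloxy)-4-methoxyphenyl]-2-methoxypropan-1-ol F6. TEMPO (cat.) with PhI(OAc)2 in MeCN/H2O should oxidise it to acid 14, where the route is rejoined; step 6 is then not needed.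

Step 8. Excess Lewis acid may cleave further methyl ethers (C3, C7 or C4') or open ring C at the C2–O1 bond while the three dealkylations are driven to completion. The fallback separates the two events and ends with a neutral hydrogenolysis. From chromanone 16, MgI2·OEt2 (toluene/Et2O, rt → 40 °C) should remove only the chelated C5 methyl, giving the 5-hydroxy compound (2R,3R)-6-(benzyloxy)-2-[3-(benzyloxy)-4-methoxyphenyl]-5-hydroxy-3,7-dimethoxychroman-4-one F7. H2 (1 atm) over Pd/C in EtOAc at rt should then remove both benzyl groups and give target 17.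

**Further compounds**

F1 | step 7 | (2R,3R)-3-[4-(benzyloxy)-3,5-dimethoxyphenoxy]-3-[3-(benzyloxy)-4-methoxyphenyl]-N,2-dimethoxy-N-methylpropanamide | COc1ccc([C@H]([C@@H](OC)C(=O)N(C)OC)Oc2cc(OC)c(OCc3ccccc3)c(OC)c2)cc1OCc1ccccc1
F2 | step 7 | (2R,3R)-3-[4-(benzyloxy)-2-bromo-3,5-dimethoxyphenoxy]-3-[3-(benzyloxy)-4-methoxyphenyl]-N,2-dimethoxy-N-methylpropanamide | COc1ccc([C@H]([C@@H](OC)C(=O)N(C)OC)Oc2cc(OC)c(OCc3ccccc3)c(OC)c2Br)cc1OCc1ccccc1
F3 | step 5 | (1S,2S)-1-[3-(benzyloxy)-4-methoxyphenyl]-2-methoxypropane-1,3-diol | COc1ccc([C@@H]([C@@H](OC)CO)O)cc1OCc1ccccc1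
F4 | step 5 | (1S,2S)-1-[3-(benzyloxy)-4-methoxyphenyl]-3-[(tert-butyldimethylsilyl)oxy]-2-methoxypropan-1-ol | COc1ccc([C@@H]([C@@H](OC)CO[Si](C)(C)C(C)(C)C)O)cc1OCc1ccccc1
F5 | step 5 | tert-butyl{[(2S,3R)-3-[4-(benzyloxy)-3,5-dimethoxyphenoxy]-3-[3-(benzyloxy)-4-methoxyphenyl]-2-methoxypropyl]oxy}dimethylsilane | COc1ccc([C@H]([C@@H](OC)CO[Si](C)(C)C(C)(C)C)Oc2cc(OC)c(OCc3ccccc3)c(OC)c2)cc1OCc1ccccc1
F6 | step 5 | (2S,3R)-3-[4-(benzyloxy)-3,5-dimethoxyphenoxy]-3-[3-(benzyloxy)-4-methoxyphenyl]-2-methoxypropan-1-ol | COc1ccc([C@H]([C@@H](OC)CO)Oc2cc(OC)c(OCc3ccccc3)c(OC)c2)cc1OCc1ccccc1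
F7 | step 8 | (2R,3R)-6-(benzyloxy)-2-[3-(benzyloxy)-4-methoxyphenyl]-5-hydroxy-3,7-dimethoxychroman-4-one | COc1ccc([C@H]2Oc3cc(OC)c(OCc4ccccc4)c(O)c3C(=O)[C@@H]2OC)cc1OCc1ccccc1
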